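**Plan**

Numbering: isochromene numbering; ring A = pyran (O2, C1, C3, C4, C4a, C8a), ring B = carbocycle (C4a, C5, C6, C7, C8, C8a), side chain C9–C14 on C3.
Cuts: the C8 carbinol is traced back to a C8 ketone, so C7/C8 become an α-ketol. The C7–C8 bond of ring B is then cut as a crossed benzoin to the monocyclic 4-ylidene-4H-pyran 19. Next come C4a=C5 (Meyer–Schuster, to 4-pyranone 15 and but-3-yn-2-ol), then ring A at O2–C3 and C8a–C1 (formylation/oxa-Michael of ynone 13), then C4–C4a (acetylide plus Weinreb amide).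
Forward order: side-chain epoxy alkyne 10 → ynone 13 → ring A as 4-pyranone 15 → pyranylidene keto-aldehyde 19 → ring B by C7–C8 bond formation → C8 reduction → desilylation.
Enabling feature: C8 sits on C8a, the β-carbon of the C1=C8a enol ether, so as a formyl group it cannot enolise. C7 is the acetyl carbonyl of a 1,2-dione carried by the exocyclic C4a=C5 bond. The C8a–C4a=C5–C6 spine of ring A holds C8 and C7 in a 1,6-relationship, and C6, a vinylogous pyranone carbonyl, is the less electrophilic ketone.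
Stereochemistry: C13/C14 from ethyl (S)-3-hydroxybutanoate and anti-selective Fráter–Seebach methylation; C9/C10 from Sharpless epoxidation with L-(+)-diethyl tartrate; C7 from the chiral triazolylidene in the benzoin step; C8 from hydride delivery directed by the C7 hydroxyl; both alkenes E from stabilised Wittig reactions.

Key step: step 15

Assumption: the (5aR,10bS) triazolium salt is taken to give the 7R ketol 20; if the sense of induction is the opposite, its commercial antipode is used with no other change.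
Remark: 18 and 19 are written as the Z isomers at the exocyclic C4a=C5 bond; this push–pull bond is expected to rotate freely, so its geometry is not a stereochemical issue.
Abbreviation in names: Ep = 3-[(2E,4R,5S)-5-[(tert-butyldimethylsilyl)oxy]-4-methylhex-2-en-2-yl]-2-methyloxiran-2-yl, (2R,3S) when bound to ring A, with the same absolute arrangement in every compound (full SMILES in the compound list).

**Route**

Step 1
Reactants: 1 ethyl (3S)-3-hydroxybutanoate
Product: 2 ethyl (2S,3S)-3-hydroxy-2-methylbutanoate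
Conditions: LiN(iPr)2 (2.2 equiv), THF, −50 → −20 °C; MeI, DMPU, −78 → 0 °C; H2O
Reagents that add atoms: iodomethane, CI
Why: Fráter–Seebach alkylation, in which the chelated lithium alkoxide–enolate dianion is methylated on the face opposite the C3 methyl group, which should set C2 as 2S (anti).

Step 2
Reactants: 2 ethyl (2S,3S)-3-hydroxy-2-methylbutanoate
Product: 3 ethyl (2S,3S)-3-[(tert-butyldimethylsilyl)oxy]-2-methylbutanoate
Conditions: TBSCl, imidazole, DMF, rt
Reagents that add atoms: tert-butyldimethylsilyl chloride, CC(C)(C)[Si](C)(C)Cl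
Why: Standard silylation of a secondary alcohol; the silyl ether blocks retro-aldol and over-oxidation in later steps.

Step 3
Reactants: 3 ethyl (2S,3S)-3-[(tert-butyldimethylsilyl)oxy]-2-methylbutanoate
Product: 4 (2S,3S)-3-[(tert-butyldimethylsilyl)oxy]-2-methylbutanal
Conditions: iBu2AlH (1.05 equiv), CH2Cl2, −78 °C; Rochelle salt
Reagents that add atoms: none
Why: Partial ester reduction through the tetrahedral aluminium hemiacetal, which is stable at −78 °C, so the α-stereocentre should not epimerise.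

Step 4
Reactants: 4 (2S,3S)-3-[(tert-butyldimethylsilyl)oxy]-2-methylbutanal
Product: 5 (2E,4R,5S)-5-[(tert-butyldimethylsilyl)oxy]-2,4-dimethylhex-2-enal
Conditions: Ph3P=C(CH3)CHO, toluene, 90 °C
Reagents that add atoms: 2-(triphenylphosphoranylidene)propanal, CC(C=O)=P(c1ccccc1)(c1ccccc1)c1ccccc1
Why: Wittig olefination with a stabilised formyl ylide, which should give the E-trisubstituted enal (C11=C12).

Step 5
Reactants: 5 (2E,4R,5S)-5-[(tert-butyldimethylsilyl)oxy]-2,4-dimethylhex-2-enal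
Product: 6 ethyl (2E,4E,6R,7S)-7-[(tert-butyldimethylsilyl)oxy]-2,4,6-trimethylocta-2,4-dienoate
Conditions: Ph3P=C(CH3)CO2Et, toluene, 80 °C
Reagents that add atoms: ethyl 2-(triphenylphosphoranylidene)propanoate, CCOC(=O)C(C)=P(c1ccccc1)(c1ccccc1)c1ccccc1
Why: Second stabilised Wittig olefination, which should give the E-configured C9=C10 bond.

Step 6
Reactants: 6 ethyl (2E,4E,6R,7S)-7-[(tert-butyldimethylsilyl)oxy]-2,4,6-trimethylocta-2,4-dienoate
Product: 7 (2E,4E,6R,7S)-7-[(tert-butyldimethylsilyl)oxy]-2,4,6-trimethylocta-2,4-dien-1-ol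
Conditions: iBu2AlH (2.5 equiv), CH2Cl2, −78 °C; Rochelle salt
Reagents that add atoms: none
Why: 1,2-Reduction of the dienoate by iBu2AlH should give the allylic alcohol without touching the diene.

Step 7
Reactants: 7 (2E,4E,6R,7S)-7-[(tert-butyldimethylsilyl)oxy]-2,4,6-trimethylocta-2,4-dien-1-ol
Product: 8 [(2S,3S)-3-[(2E,4R,5S)-5-[(tert-butyldimethylsilyl)oxy]-4-methylhex-2-en-2-yl]-2-methyloxiran-2-yl]methanol
Conditions: Ti(OiPr)4 (10 mol %), L-(+)-diethyl tartrate (12 mol %), tBuOOH (anhydrous), 4 Å molecular sieves, CH2Cl2, −20 °C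
Reagents that add atoms: tert-butyl hydroperoxide, CC(C)(C)OO
Why: Sharpless asymmetric epoxidation acts only on the alkene allylic to the hydroxyl group, and the L-(+)-tartrate should deliver oxygen to the face that sets C9 and C10 as required (reagent control).

Step 8
Reactants: 8 [(2S,3S)-3-[(2E,4R,5S)-5-[(tert-butyldimethylsilyl)oxy]-4-methylhex-2-en-2-yl]-2-methyloxiran-2-yl]methanol
Product: 9 (2R,3S)-3-[(2E,4R,5S)-5-[(tert-butyldimethylsilyl)oxy]-4-methylhex-2-en-2-yl]-2-methyloxirane-2-carbaldehyde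
Conditions: Dess–Martin periodinane, NaHCO3, CH2Cl2, 0 °C → rt
Reagents that add atoms: none
Why: Buffered Dess–Martin oxidation of the primary alcohol; the aldehyde carbon is attached to a quaternary epoxide carbon and cannot epimerise.

Step 9
Reactants: 9 (2R,3S)-3-[(2E,4R,5S)-5-[(tert-butyldimethylsilyl)oxy]-4-methylhex-2-en-2-yl]-2-methyloxirane-2-carbaldehyde
Product: 10 (2S,3S)-2-ethynyl-3-[(2E,4R,5S)-5-[(tert-butyldimethylsilyl)oxy]-4-methylhex-2-en-2-yl]-2-methyloxirane
Conditions: dimethyl (1-diazo-2-oxopropyl)phosphonate, K2CO3, MeOH, 0 °C → rt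
Reagents that add atoms: dimethyl (1-diazo-2-oxopropyl)phosphonate, COP(=O)(OC)C(=[N+]=[N-])C(C)=O
Why: Seyferth–Gilbert homologation with the Ohira–Bestmann reagent should convert the aldehyde into the terminal alkyne (C3≡C4) under conditions mild enough for the epoxide.

Step 10
Reactants: 11 methyl 3,3-dimethoxypropanoate
Product: 12 N-methoxy-N-methyl-3,3-dimethoxypropanamide
Conditions: MeNH(OMe)·HCl, iPrMgCl, THF, −20 °C
Reagents that add atoms: N,O-dimethylhydroxylamine hydrochloride, CNOC.Cl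
Why: Weinreb amide formation by attack of the chloromagnesium amide on the ester at low temperature.

Step 11
Reactants: 10 (2S,3S)-2-ethynyl-3-[(2E,4R,5S)-5-[(tert-butyldimethylsilyl)oxy]-4-methylhex-2-en-2-yl]-2-methyloxirane; 12 N-methoxy-N-methyl-3,3-dimethoxypropanamide
Product: 13 1-Ep-5,5-dimethoxypent-1-yn-3-one
Conditions: 10, n-BuLi, THF, −78 °C; then 12, −78 → −20 °C; H2O
Reagents that add atoms: none
Why: Weinreb ketone synthesis, in which the lithium acetylide adds once and the chelated tetrahedral intermediate prevents over-addition; this forms the C4–C4a bond.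

Step 12
Reactants: 13 1-Ep-5,5-dimethoxypent-1-yn-3-one
Product: 15 5-(dimethoxymethyl)-2-Ep-4H-pyran-4-one, via hydroxymethylene ynone 14 (not isolated)
Conditions: LiN(SiMe3)2 (2.1 equiv), THF, −78 °C; HCO2CH2CF3, −78 → 0 °C; AcOH; then DABCO (20 mol %), CH2Cl2, rt
Reagents that add atoms: 2,2,2-trifluoroethyl formate, O=COCC(F)(F)F
Why: Claisen formylation at the only enolisable carbon (C8a) installs C1, and 6-endo-dig oxa-Michael addition of the hydroxymethylene oxygen to the ynone should close ring A as a 4-pyranone.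

Step 13
Reactants: 15 5-(dimethoxymethyl)-2-Ep-4H-pyran-4-one; 16 (2S)-but-3-yn-2-ol
Product: 18 (4Z)-4-[(3S)-3-hydroxy-2-oxobutylidene]-6-Ep-4H-pyran-3-carbaldehyde, via pyranol 17 (not isolated)
Conditions: 16 (1.5 equiv), n-BuLi (3.0 equiv), THF, −78 → 0 °C; then 15, −78 °C; then 5 % aq. oxalic acid, THF, 0 °C → rt
Reagents that add atoms: water, O
Why: 1,2-Addition of the dilithiated butynol to the pyranone carbonyl, then Meyer–Schuster rearrangement through the 4-alkynylpyrylium ion with water adding at C6, should give the C4a=C5–C6(=O) unit while the same mild acid unmasks the C8 formyl group.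

Step 14
Reactants: 18 (4Z)-4-[(3S)-3-hydroxy-2-oxobutylidene]-6-Ep-4H-pyran-3-carbaldehyde
Product: 19 (4Z)-4-(2,3-dioxobutylidene)-6-Ep-4H-pyran-3-carbaldehyde
Conditions: Dess–Martin periodinane, NaHCO3, CH2Cl2, 0 °C
Reagents that add atoms: none
Why: Dess–Martin oxidation of the α-hydroxy ketone to the 1,2-dione, which makes C7 an electrophilic acetyl carbonyl and removes the temporary C7 stereocentre.

Step 15
Reactants: 19 (4Z)-4-(2,3-dioxobutylidene)-6-Ep-4H-pyran-3-carbaldehyde
Product: 20 (7R)-7-hydroxy-7-methyl-3-Ep-6H-isochromene-6,8(7H)-dione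
Conditions: (5aR,10bS)-2-(pentafluorophenyl)-5a,10b-dihydro-4H,6H-indeno[2,1-b][1,2,4]triazolo[4,3-d][1,4]oxazin-2-ium tetrafluoroborate (10 mol %), Et3N (10 mol %), 4 Å molecular sieves, toluene (dilute), rt
Reagents that add atoms: none
Why: The triazolylidene adds to the C8 formyl group and proton transfer gives the Breslow enaminol, an acyl anion equivalent at C8 that attacks the C7 acetyl carbonyl of the 1,2-dione and then releases the carbene, leaving the C8 ketone and the C7 tertiary alcohol. The closest known reaction type is the asymmetric intramolecular crossed aldehyde–ketone benzoin cyclisation. Ring B (C4a–C5–C6–C7–C8–C8a) closes in the 6-exo-trig mode at the C7 carbonyl. C7 is the only new stereocentre and is set by the catalyst: the cis-fused indane wall of the aminoindanol backbone shields one face of the enaminol and the enaminol O–H···O=C7 hydrogen bond orients the ketone, which should give 7R. The step needs attack at C7 and not at C6 (5-exo) and no escape through a homoenolate or an intermolecular benzoin; C6 is deactivated as a vinylogous pyranone carbonyl (conjugated through C5=C4a–C4=C3 to O2) while C7 is activated by the adjacent carbonyl, and the formyl group sits on C8a of the C1=C8a enol ether, so it cannot enolise and its homoenolate position C1 is an oxygen-bearing ring carbon. The push–pull C4a=C5 bond should rotate freely under these conditions, so both geometric isomers of 19 converge on 20.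

Step 16
Reactants: 20 (7R)-7-hydroxy-7-methyl-3-Ep-6H-isochromene-6,8(7H)-dione
Product: 21 (7S,8R)-7,8-dihydroxy-7-methyl-3-Ep-7,8-dihydro-6H-isochromen-6-one
Conditions: Me4NBH(OAc)3, MeCN–AcOH (4:1), −30 °C
Reagents that add atoms: none
Why: Hydroxyl-directed (Saksena–Evans) reduction, in which the C7 hydroxyl binds boron and delivers hydride to C8 on its own face so that the new C8 hydroxyl should be trans to it (8R); C6 should stay untouched because it is the vinylogous pyranone carbonyl and is the site protonated by the acid.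

Step 17
Reactants: 21 (7S,8R)-7,8-dihydroxy-7-methyl-3-Ep-7,8-dihydro-6H-isochromen-6-one
Product: 22 Pestaphilone D, (7S,8R)-7,8-dihydroxy-3-[(2R,3S)-3-[(2E,4R,5S)-5-hydroxy-4-methylhex-2-en-2-yl]-2-methyloxiran-2-yl]-7-methyl-7,8-dihydro-6H-isochromen-6-one
Conditions: HF·pyridine, excess pyridine, THF, 0 °C → rt
Reagents that add atoms: none
Why: Fluoride cleavage of the secondary silyl ether, buffered by pyridine so that the allylic epoxide and the β-hydroxy ketone (retro-aldol) should survive.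

**Compound list**

1 | ethyl (3S)-3-hydroxybutanoate | CCOC(=O)C[C@H](C)O | starting material
2 | ethyl (2S,3S)-3-hydroxy-2-methylbutanoate | CCOC(=O)[C@@H](C)[C@H](C)O | intermediate
3 | ethyl (2S,3S)-3-[(tert-butyldimethylsilyl)oxy]-2-methylbutanoate | CCOC(=O)[C@@H](C)[C@H](C)O[Si](C)(C)C(C)(C)C | intermediate
4 | (2S,3S)-3-[(tert-butyldimethylsilyl)oxy]-2-methylbutanal | O=C[C@@H](C)[C@H](C)O[Si](C)(C)C(C)(C)C | intermediate
5 | (2E,4R,5S)-5-[(tert-butyldimethylsilyl)oxy]-2,4-dimethylhex-2-enal | O=C/C(C)=C/[C@@H](C)[C@H](C)O[Si](C)(C)C(C)(C)C | intermediate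
6 | ethyl (2E,4E,6R,7S)-7-[(tert-butyldimethylsilyl)oxy]-2,4,6-trimethylocta-2,4-dienoate | CCOC(=O)/C(C)=C/C(C)=C/[C@@H](C)[C@H](C)O[Si](C)(C)C(C)(C)C | intermediate
7 | (2E,4E,6R,7S)-7-[(tert-butyldimethylsilyl)oxy]-2,4,6-trimethylocta-2,4-dien-1-ol | OC/C(C)=C/C(C)=C/[C@@H](C)[C@H](C)O[Si](C)(C)C(C)(C)C | intermediate
8 | [(2S,3S)-3-[(2E,4R,5S)-5-[(tert-butyldimethylsilyl)oxy]-4-methylhex-2-en-2-yl]-2-methyloxiran-2-yl]methanol | C/C(=C\[C@@H](C)[C@H](C)O[Si](C)(C)C(C)(C)C)[C@@H]1O[C@@]1(C)CO | intermediate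
9 | (2R,3S)-3-[(2E,4R,5S)-5-[(tert-butyldimethylsilyl)oxy]-4-methylhex-2-en-2-yl]-2-methyloxirane-2-carbaldehyde | C/C(=C\[C@@H](C)[C@H](C)O[Si](C)(C)C(C)(C)C)[C@@H]1O[C@@]1(C)C=O | intermediate
10 | (2S,3S)-2-ethynyl-3-[(2E,4R,5S)-5-[(tert-butyldimethylsilyl)oxy]-4-methylhex-2-en-2-yl]-2-methyloxirane | C/C(=C\[C@@H](C)[C@H](C)O[Si](C)(C)C(C)(C)C)[C@@H]1O[C@@]1(C)C#C | intermediate
11 | methyl 3,3-dimethoxypropanoate | COC(=O)CC(OC)OC | starting material
12 | N-methoxy-N-methyl-3,3-dimethoxypropanamide | CON(C)C(=O)CC(OC)OC | intermediate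
13 | 1-[(2S,3S)-3-[(2E,4R,5S)-5-[(tert-butyldimethylsilyl)oxy]-4-methylhex-2-en-2-yl]-2-methyloxiran-2-yl]-5,5-dimethoxypent-1-yn-3-one | C/C(=C\[C@@H](C)[C@H](C)O[Si](C)(C)C(C)(C)C)[C@@H]1O[C@@]1(C)C#CC(=O)CC(OC)OC | intermediate
14 | 4-(hydroxymethylidene)-5,5-dimethoxy-1-[(2S,3S)-3-[(2E,4R,5S)-5-[(tert-butyldimethylsilyl)oxy]-4-methylhex-2-en-2-yl]-2-methyloxiran-2-yl]pent-1-yn-3-one (enol of the 4-formyl ketone) | C/C(=C\[C@@H](C)[C@H](C)O[Si](C)(C)C(C)(C)C)[C@@H]1O[C@@]1(C)C#CC(=O)C(=CO)C(OC)OC | intermediate (not isolated)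
15 | 5-(dimethoxymethyl)-2-[(2R,3S)-3-[(2E,4R,5S)-5-[(tert-butyldimethylsilyl)oxy]-4-methylhex-2-en-2-yl]-2-methyloxiran-2-yl]-4H-pyran-4-one | C/C(=C\[C@@H](C)[C@H](C)O[Si](C)(C)C(C)(C)C)[C@@H]1O[C@@]1(C)C1=CC(=O)C(C(OC)OC)=CO1 | intermediate
16 | (2S)-but-3-yn-2-ol | C#C[C@H](C)O | starting material
17 | 5-(dimethoxymethyl)-4-[(3S)-3-hydroxybut-1-yn-1-yl]-2-[(2R,3S)-3-[(2E,4R,5S)-5-[(tert-butyldimethylsilyl)oxy]-4-methylhex-2-en-2-yl]-2-methyloxiran-2-yl]-4H-pyran-4-ol (both epimers at the pyranol carbon) | C/C(=C\[C@@H](C)[C@H](C)O[Si](C)(C)C(C)(C)C)[C@@H]1O[C@@]1(C)C1=CC(O)(C#C[C@H](C)O)C(C(OC)OC)=CO1 | intermediate (not isolated)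
18 | (4Z)-4-[(3S)-3-hydroxy-2-oxobutylidene]-6-[(2R,3S)-3-[(2E,4R,5S)-5-[(tert-butyldimethylsilyl)oxy]-4-methylhex-2-en-2-yl]-2-methyloxiran-2-yl]-4H-pyran-3-carbaldehyde | C/C(=C\[C@@H](C)[C@H](C)O[Si](C)(C)C(C)(C)C)[C@@H]1O[C@@]1(C)C1=C/C(=C/C(=O)[C@H](C)O)C(C=O)=CO1 | intermediate
19 | (4Z)-4-(2,3-dioxobutylidene)-6-[(2R,3S)-3-[(2E,4R,5S)-5-[(tert-butyldimethylsilyl)oxy]-4-methylhex-2-en-2-yl]-2-methyloxiran-2-yl]-4H-pyran-3-carbaldehyde | C/C(=C\[C@@H](C)[C@H](C)O[Si](C)(C)C(C)(C)C)[C@@H]1O[C@@]1(C)C1=C/C(=C/C(=O)C(C)=O)C(C=O)=CO1 | intermediate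
20 | (7R)-7-hydroxy-7-methyl-3-[(2R,3S)-3-[(2E,4R,5S)-5-[(tert-butyldimethylsilyl)oxy]-4-methylhex-2-en-2-yl]-2-methyloxiran-2-yl]-6H-isochromene-6,8(7H)-dione | C/C(=C\[C@@H](C)[C@H](C)O[Si](C)(C)C(C)(C)C)[C@@H]1O[C@@]1(C)C1=CC2=CC(=O)[C@@](C)(O)C(=O)C2=CO1 | intermediate
21 | (7S,8R)-7,8-dihydroxy-7-methyl-3-[(2R,3S)-3-[(2E,4R,5S)-5-[(tert-butyldimethylsilyl)oxy]-4-methylhex-2-en-2-yl]-2-methyloxiran-2-yl]-7,8-dihydro-6H-isochromen-6-one | C/C(=C\[C@@H](C)[C@H](C)O[Si](C)(C)C(C)(C)C)[C@@H]1O[C@@]1(C)C1=CC2=CC(=O)[C@@](C)(O)[C@H](O)C2=CO1 | intermediate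
22 | Pestaphilone D, (7S,8R)-7,8-dihydroxy-3-[(2R,3S)-3-[(2E,4R,5S)-5-hydroxy-4-methylhex-2-en-2-yl]-2-methyloxiran-2-yl]-7-methyl-7,8-dihydro-6H-isochromen-6-one | C/C(=C\[C@@H](C)[C@H](C)O)[C@@H]1O[C@@]1(C)C1=CC2=CC(=O)[C@@](C)(O)[C@H](O)C2=CO1 | target

**Count and risks**

Total step count: 17. Longest linear sequence: 16 steps (steps 1–9 and 11–17; step 10 is a one-step side branch).

Most likely to fail:

Step 15. The carbene may add to C1 of the pyran or divert the formyl group down a homoenolate path, facial selectivity at C7 may be poor, or hydration at C1 with ring-chain isomerisation of 19 may outrun cyclisation. The fallback closes the same C7–C8 bond by an intramolecular aldol reaction at the alcohol oxidation level. It sets out from 18: TESOTf and 2,6-lutidine (CH2Cl2, −78 °C) should give the triethylsilyl ether of 18 F1. LiN(SiMe3)2 (THF, −78 °C) should then form the C7 enolate, which adds to the C8 formyl group (6-enolendo-exo-trig) through a lithium-bridged transition state to give the trans 7-silyloxy-8-ol F2. The absolute configuration at C7/C8 is not controlled there; because the side chain is enantiopure, the two trans isomers are diastereomers and would be separated by chromatography, with the unwanted one recycled by base-mediated retro-aldol equilibration. HF·pyridine then removes both silyl groups, and the fallback comes back to the route at 22.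

Step 13. The acetylide may add in conjugate fashion at C1 and not at the pyranone carbonyl; the acid needed for rearrangement and acetal cleavage may open the allylic epoxide; or water may add at C1 of the product and trigger ring-chain isomerisation. The fallback avoids the carbonyl addition and the rearrangement by an Eschenmoser sulfide contraction. It sets out from 15: Lawesson's reagent (toluene, 60 °C) should give the 4H-pyran-4-thione F3. S-Alkylation with 1-bromobutane-2,3-dione (acetone, rt) should give the 4-[(2,3-dioxobutyl)sulfanyl]pyrylium bromide F4. Ph3P and Et3N (CH2Cl2, rt) should extrude sulfur to give the dimethyl acetal of 19 F5. Brief treatment with oxalic acid on wet silica should then free the formyl group, and the fallback comes back to the route at 19 (steps 13 and 14 are bypassed).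

Step 16. Hydride may be transferred to C1 (conjugate) or to C6; the acetic acid medium may ionise the allylic epoxide; or facial selectivity may erode if the borohydride does not bind the C7 hydroxyl. The fallback replaces substrate-directed borohydride delivery by acid-free, catalyst-controlled transfer hydrogenation. It sets out from 20: RuCl(p-cymene)[(S,S)-TsDPEN] with the HCO2H–Et3N azeotrope (CH2Cl2, rt) should reduce the C8 enone carbonyl by outer-sphere hydride transfer to give 21 directly, where it comes back to the route; no new compound arises (F0).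

Further compounds
F1 | step 15 | (4Z)-4-[(3S)-2-oxo-3-[(triethylsilyl)oxy]butylidene]-6-[(2R,3S)-3-[(2E,4R,5S)-5-[(tert-butyldimethylsilyl)oxy]-4-methylhex-2-en-2-yl]-2-methyloxiran-2-yl]-4H-pyran-3-carbaldehyde | C/C(=C\[C@@H](C)[C@H](C)O[Si](C)(C)C(C)(C)C)[C@@H]1O[C@@]1(C)C1=C/C(=C/C(=O)[C@H](C)O[Si](CC)(CC)CC)C(C=O)=CO1
F2 | step 15 | (7S,8R)-8-hydroxy-7-methyl-7-[(triethylsilyl)oxy]-3-[(2R,3S)-3-[(2E,4R,5S)-5-[(tert-butyldimethylsilyl)oxy]-4-methylhex-2-en-2-yl]-2-methyloxiran-2-yl]-7,8-dihydro-6H-isochromen-6-one | C/C(=C\[C@@H](C)[C@H](C)O[Si](C)(C)C(C)(C)C)[C@@H]1O[C@@]1(C)C1=CC2=CC(=O)[C@@](C)(O[Si](CC)(CC)CC)[C@H](O)C2=CO1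
F3 | step 13 | 5-(dimethoxymethyl)-2-[(2R,3S)-3-[(2E,4R,5S)-5-[(tert-butyldimethylsilyl)oxy]-4-methylhex-2-en-2-yl]-2-methyloxiran-2-yl]-4H-pyran-4-thione | C/C(=C\[C@@H](C)[C@H](C)O[Si](C)(C)C(C)(C)C)[C@@H]1O[C@@]1(C)C1=CC(=S)C(C(OC)OC)=CO1
F4 | step 13 | 5-(dimethoxymethyl)-4-[(2,3-dioxobutyl)sulfanyl]-2-[(2R,3S)-3-[(2E,4R,5S)-5-[(tert-butyldimethylsilyl)oxy]-4-methylhex-2-en-2-yl]-2-methyloxiran-2-yl]pyrylium bromide | C/C(=C\[C@@H](C)[C@H](C)O[Si](C)(C)C(C)(C)C)[C@@H]1O[C@@]1(C)C1=[O+]C=C(C(OC)OC)C(SCC(=O)C(C)=O)=C1.[Br-]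
F5 | step 13 | (1Z)-1-[5-(dimethoxymethyl)-2-[(2R,3S)-3-[(2E,4R,5S)-5-[(tert-butyldimethylsilyl)oxy]-4-methylhex-2-en-2-yl]-2-methyloxiran-2-yl]-4H-pyran-4-ylidene]butane-2,3-dione | C/C(=C\[C@@H](C)[C@H](C)O[Si](C)(C)C(C)(C)C)[C@@H]1O[C@@]1(C)C1=C/C(=C/C(=O)C(C)=O)C(C(OC)OC)=CO1
F0 | step 16 | none | none
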